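**Retrosynthetic overview**
1. The C1=N bond is cut back to an ortho-(2-aminopropyl)acetophenone, and the benzene ring of the isoquinoline is cut by a [4+2] benzannulation into a naphthyl-substituted vinylketene acetal (C5–C8) and a chiral alkynyl ketone (C4a and C8a with the acetyl and aminopropyl arms).
2. Both rings of the dihydroisoquinoline are therefore made last, in one flask: Diels–Alder/aromatisation builds the benzene ring, then N-deprotection closes the dihydropyridine ring.
3. The biaryl axis is not made by aryl–aryl coupling; it is laid down earlier as an aryl–vinyl bond (Negishi) before the second arene exists.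
4. The alkynyl ketone comes from a D-alaninol-derived cyclic sulfamidate (source of the only stereocentre, C-3), ethynyltrimethylsilane and a Weinreb amide.
5. Ring order: naphthalene carbocycle first (aryne annulation of 3-methoxybenzyne with a senecioamide dienolate), then the isoquinoline benzene ring and its nitrogen ring in the final step.

Assumption: the SMILES defines only C-3 (R); the C7–C1' biaryl axis is unspecified, so it is not controlled and the (3R) product is taken as whatever atropisomer mixture forms.

**Route**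

Step 1
Reactants: 1 3-bromoanisole; 2 N,N-diethyl-3-methylbut-2-enamide
Product: 5 1,8-dimethoxy-3-methylnaphthalene, via 3-methoxybenzyne 3 (not isolated), via lithium 8-methoxy-3-methylnaphthalen-1-olate 4 (not isolated)
Conditions: lithium diisopropylamide (3 equiv), THF, −78 °C to rt; then Me2SO4, DMPU, 0 °C to rt
Reagents that add atoms: dimethyl sulfate, COS(=O)(=O)OC
Why: anionic aryne annulation, in which the γ-carbon of the lithium dienolate of 2 adds to 3 at the carbon remote from OMe, the aryl anion formed ortho to OMe acylates itself on the amide carbonyl (Dieckmann-type closure, loss of LiNEt2) to give the peri-methoxy naphtholate 4 regioselectively, and 4 is O-methylated in the same flask (Williamson ether synthesis); no stereocentre is formed.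

Step 2
Reactants: 5 1,8-dimethoxy-3-methylnaphthalene
Product: 6 1-bromo-4,5-dimethoxy-2-methylnaphthalene
Conditions: N-bromosuccinimide (1.0 equiv), MeCN, 0 °C, dark
Reagents that add atoms: N-bromosuccinimide, O=C1CCC(=O)N1Br
Why: electrophilic aromatic bromination is expected at C-4 of 5, the position para to the C-1 methoxy group and further activated by the ortho methyl group, which is C-1' of the target.

Step 3
Reactants: 6 1-bromo-4,5-dimethoxy-2-methylnaphthalene; 7 methyl 2-bromobut-2-enoate
Product: 10 methyl 2-(4,5-dimethoxy-2-methylnaphthalen-1-yl)but-2-enoate, via (4,5-dimethoxy-2-methylnaphthalen-1-yl)lithium 8 (not isolated), via (4,5-dimethoxy-2-methylnaphthalen-1-yl)zinc chloride 9 (not isolated)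
Conditions: n-BuLi, THF, −78 °C; ZnCl2, −78 °C to rt; then 7, Pd(OAc)2 (3 mol %), SPhos (6 mol %), THF, 60 °C
Reagents that add atoms: none
Why: bromine–lithium exchange, transmetalation to zinc and Negishi cross-coupling with the α-bromo enoate make the future biaryl bond as a less hindered aryl–vinyl bond, the bulky biarylphosphine copes with the di-ortho-substituted arylzinc, and the alkene geometry of 10 does not matter because step 4 erases it.

Step 4
Reactants: 10 methyl 2-(4,5-dimethoxy-2-methylnaphthalen-1-yl)but-2-enoate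
Product: 12 tert-butyl{[1-methoxy-2-(4,5-dimethoxy-2-methylnaphthalen-1-yl)buta-1,3-dien-1-yl]oxy}dimethylsilane, via lithium dienolate 11 (not isolated)
Conditions: lithium diisopropylamide, THF–DMPU, −78 °C; then t-BuMe2SiCl, −78 to 0 °C; non-aqueous work-up
Reagents that add atoms: tert-butyldimethylsilyl chloride, CC(C)(C)[Si](C)(C)Cl
Why: γ-deprotonation of the α,β-unsaturated ester gives the extended dienolate 11 and the hard silyl chloride reacts on oxygen (O-silylation), giving the vinylketene silyl acetal, a 1,1-dioxygenated diene of fixed regiochemistry; no stereocentre.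

Step 5
Reactants: 13 tert-butyl (4R)-4-methyl-1,2,3-oxathiazolidine-3-carboxylate 2,2-dioxide; 14 ethynyltrimethylsilane
Product: 18 tert-butyl N-[(2R)-pent-4-yn-2-yl]carbamate, via lithium (trimethylsilyl)acetylide 15 (not isolated), via lithium N-Boc sulfamate 16 (not isolated), via C-silylated alkyne carbamate 17 (not isolated)
Conditions: 14, n-BuLi, THF, −78 °C; then 13, −78 °C to rt; 1 M aq. citric acid, rt; then K2CO3 (cat.), MeOH, rt
Reagents that add atoms: none
Why: SN2 ring opening of the cyclic sulfamidate by the acetylide occurs only at the primary O–CH2 carbon, so the (R) C–N stereocentre from the chiral pool (D-alaninol) is untouched, after which mild acid hydrolyses the N-sulfamate and K2CO3/MeOH removes the C-silyl group.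

Step 6
Reactants: 18 tert-butyl N-[(2R)-pent-4-yn-2-yl]carbamate; 19 N-methoxy-N-methylacetamide
Product: 21 tert-butyl N-[(2R)-6-oxohept-4-yn-2-yl]carbamate, via N,C-dilithio derivative 20 (not isolated)
Conditions: n-BuLi (2.1 equiv), THF, −78 °C; then 19, −78 to 0 °C; H2O
Reagents that add atoms: none
Why: Weinreb ketone synthesis, in which the acetylide carbon of dianion 20 adds once to the N-methoxy-N-methylamide (stable chelated tetrahedral intermediate) and work-up releases the alkynyl methyl ketone; the stereocentre is not involved.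

Step 7
Reactants: 12 tert-butyl{[1-methoxy-2-(4,5-dimethoxy-2-methylnaphthalen-1-yl)buta-1,3-dien-1-yl]oxy}dimethylsilane; 21 tert-butyl N-[(2R)-6-oxohept-4-yn-2-yl]carbamate
Product: 26 (3R)-7-(4,5-dimethoxy-2-methylnaphthalen-1-yl)-8-methoxy-1,3-dimethyl-3,4-dihydroisoquinoline, via cyclohexadiene ketal cycloadduct 22 (not isolated), via aryl silyl ether 23 (not isolated), via keto carbamate 24 (not isolated), via amino ketone 25 (not isolated)
Conditions: PhMe, 100 °C (sealed tube); then CsF, MeI, DMF, rt; evaporate; then CF3CO2H, CH2Cl2, 0 °C to rt; aq. NaHCO3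
Reagents that add atoms: iodomethane, CI
Why: Brassard-type Diels–Alder benzannulation, in which the terminal CH2 of vinylketene acetal 12 bonds to the β-carbon of ynone 21 and the acetal carbon to the acyl-bearing carbon, so the acetyl group ends up ortho to the oxygenated carbon with the naphthyl next to it; the 3,3-dioxygenated cyclohexa-1,4-diene 22 aromatises by loss of methanol (any material that loses the silanol instead is already 24), fluoride-triggered O-methylation converges everything on 24, and acid removes the Boc group so that the amine condenses with the ortho acetyl group to the cyclic ketimine, which forms the benzene ring and the dihydropyridine ring in the same flask, while C-3 comes unchanged from 13 and the biaryl axis is not controlled.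

**Compound list**
1 | 3-bromoanisole (1-bromo-3-methoxybenzene) | COc1cccc(Br)c1 | starting material
2 | N,N-diethyl-3-methylbut-2-enamide | CCN(CC)C(=O)C=C(C)C | starting material
3 | 3-methoxybenzyne (1-methoxy-2,3-didehydrobenzene) | COC1=CC=CC#C1 | intermediate
4 | lithium 8-methoxy-3-methylnaphthalen-1-olate | [Li+].[O-]c1cc(C)cc2cccc(OC)c12 | intermediate
5 | 1,8-dimethoxy-3-methylnaphthalene | COc1cc(C)cc2cccc(OC)c12 | intermediate
6 | 1-bromo-4,5-dimethoxy-2-methylnaphthalene | COc1cc(C)c(Br)c2cccc(OC)c12 | intermediate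
7 | methyl 2-bromobut-2-enoate (E/Z mixture) | CC=C(Br)C(=O)OC | starting material
8 | (4,5-dimethoxy-2-methylnaphthalen-1-yl)lithium | [Li]c1c(C)cc(OC)c2c(OC)cccc12 | intermediate
9 | (4,5-dimethoxy-2-methylnaphthalen-1-yl)zinc chloride | Cl[Zn]c1c(C)cc(OC)c2c(OC)cccc12 | intermediate
10 | methyl 2-(4,5-dimethoxy-2-methylnaphthalen-1-yl)but-2-enoate (E/Z mixture) | CC=C(C(=O)OC)c1c(C)cc(OC)c2c(OC)cccc12 | intermediate
11 | lithium 1-methoxy-2-(4,5-dimethoxy-2-methylnaphthalen-1-yl)buta-1,3-dien-1-olate | [Li+].[O-]C(OC)=C(C=C)c1c(C)cc(OC)c2c(OC)cccc12 | intermediate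
12 | tert-butyl{[1-methoxy-2-(4,5-dimethoxy-2-methylnaphthalen-1-yl)buta-1,3-dien-1-yl]oxy}dimethylsilane (E/Z mixture at the ketene acetal) | C=CC(=C(OC)O[Si](C)(C)C(C)(C)C)c1c(C)cc(OC)c2c(OC)cccc12 | intermediate
13 | tert-butyl (4R)-4-methyl-1,2,3-oxathiazolidine-3-carboxylate 2,2-dioxide | CC(C)(C)OC(=O)N1[C@H](C)COS1(=O)=O | starting material
14 | ethynyltrimethylsilane | C#C[Si](C)(C)C | starting material
15 | lithium (trimethylsilyl)acetylide | [Li]C#C[Si](C)(C)C | intermediate
16 | lithium N-(tert-butoxycarbonyl)-N-[(2R)-5-(trimethylsilyl)pent-4-yn-2-yl]sulfamate | [Li+].[O-]S(=O)(=O)N(C(=O)OC(C)(C)C)[C@H](C)CC#C[Si](C)(C)C | intermediate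
17 | tert-butyl N-[(2R)-5-(trimethylsilyl)pent-4-yn-2-yl]carbamate | CC(C)(C)OC(=O)N[C@H](C)CC#C[Si](C)(C)C | intermediate
18 | tert-butyl N-[(2R)-pent-4-yn-2-yl]carbamate | CC(C)(C)OC(=O)N[C@H](C)CC#C | intermediate
19 | N-methoxy-N-methylacetamide | CC(=O)N(C)OC | starting material
20 | N,C-dilithio derivative of 18 | CC(C)(C)OC(=O)N([Li])[C@H](C)CC#C[Li] | intermediate
21 | tert-butyl N-[(2R)-6-oxohept-4-yn-2-yl]carbamate | CC(C)(C)OC(=O)N[C@H](C)CC#CC(C)=O | intermediate
22 | tert-butyl N-[(2R)-1-{2-acetyl-3-[(tert-butyldimethylsilyl)oxy]-3-methoxy-4-(4,5-dimethoxy-2-methylnaphthalen-1-yl)cyclohexa-1,4-dien-1-yl}propan-2-yl]carbamate (mixture at the ketal carbon) | CC(C)(C)OC(=O)N[C@H](C)CC1=C(C(C)=O)C(OC)(O[Si](C)(C)C(C)(C)C)C(c2c(C)cc(OC)c3c(OC)cccc23)=CC1 | intermediate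
23 | tert-butyl N-[(2R)-1-{2-acetyl-3-[(tert-butyldimethylsilyl)oxy]-4-(4,5-dimethoxy-2-methylnaphthalen-1-yl)phenyl}propan-2-yl]carbamate | CC(C)(C)OC(=O)N[C@H](C)Cc1ccc(-c2c(C)cc(OC)c3c(OC)cccc23)c(O[Si](C)(C)C(C)(C)C)c1C(C)=O | intermediate
24 | tert-butyl N-[(2R)-1-[2-acetyl-3-methoxy-4-(4,5-dimethoxy-2-methylnaphthalen-1-yl)phenyl]propan-2-yl]carbamate | CC(C)(C)OC(=O)N[C@H](C)Cc1ccc(-c2c(C)cc(OC)c3c(OC)cccc23)c(OC)c1C(C)=O | intermediate
25 | 1-{2-[(2R)-2-aminopropyl]-6-methoxy-5-(4,5-dimethoxy-2-methylnaphthalen-1-yl)phenyl}ethan-1-one | N[C@H](C)Cc1ccc(-c2c(C)cc(OC)c3c(OC)cccc23)c(OC)c1C(C)=O | intermediate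
26 | (3R)-7-(4,5-dimethoxy-2-methylnaphthalen-1-yl)-8-methoxy-1,3-dimethyl-3,4-dihydroisoquinoline | COc1c(-c2c(C)cc(OC)c3c(OC)cccc23)ccc2c1C(C)=N[C@H](C)C2 | target

**Step count and risks**

Total steps: 7. Longest linear sequence: 5 steps (steps 1, 2, 3, 4, 7); the ynone branch (steps 5, 6) joins at step 7.

Most likely to fail:

Step 7. The Diels–Alder reaction has to bring an internal ynone onto a diene whose acetal terminus sits next to a di-ortho-substituted naphthyl group, so it may be slow, may stop at an open-chain Michael adduct, or may give [2+2] products. The in-flask methylation adds a further point of loss. The fallback changes the diene class and sets out from arylzinc chloride 9 and ynone 21. Negishi coupling of 9 with commercial 2-iodocyclohex-2-en-1-one (Pd(OAc)2, SPhos) gives 2-(4,5-dimethoxy-2-methylnaphthalen-1-yl)cyclohex-2-en-1-one F1. Trimethyl orthoformate with catalytic TsOH under equilibrating conditions converts it into the extended dienol ether 1-methoxy-2-(4,5-dimethoxy-2-methylnaphthalen-1-yl)cyclohexa-1,3-diene F2; the cross-conjugated isomer would have to be removed. Heating F2 with 21 in o-dichlorobenzene at 150 °C gives tert-butyl N-[(2R)-1-[3-acetyl-4-methoxy-5-(4,5-dimethoxy-2-methylnaphthalen-1-yl)bicyclo[2.2.2]octa-2,5-dien-2-yl]propan-2-yl]carbamate F3, which expels ethene (Alder–Rickert) with the bridgehead methoxy group retained. The fallback comes back to the route at keto carbamate 24, which is then treated with CF3CO2H as in step 7.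

Step 2. Bromination could also go para to the other methoxy group (C-5 of 5), giving an inseparable regioisomer. The fallback changes the directing group and sets out from lithium naphtholate 4. Quenching 4 with aq. NH4Cl instead of Me2SO4 gives 8-methoxy-3-methylnaphthalen-1-ol F4. N-bromosuccinimide in MeCN at −20 °C brominates para to the free hydroxyl to give 4-bromo-8-methoxy-3-methylnaphthalen-1-ol F5, and MeI with K2CO3 in acetone then methylates the phenol. The fallback comes back at 6.

Step 3. The di-ortho-substituted arylzinc may couple poorly or homocouple. The fallback replaces cross-coupling by carbonyl chemistry and sets out from aryllithium 8. Adding 8 to excess dimethyl oxalate at −78 °C gives methyl 2-(4,5-dimethoxy-2-methylnaphthalen-1-yl)-2-oxoacetate F6. Wittig olefination of the ketone with ethylidenetriphenylphosphorane (from ethyltriphenylphosphonium bromide and KN(SiMe3)2) installs the ethylidene group. The fallback comes back at 10.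

**Further compounds**
F1 | step 7 | 2-(4,5-dimethoxy-2-methylnaphthalen-1-yl)cyclohex-2-en-1-one | O=C1CCCC=C1c2c(C)cc(OC)c3c(OC)cccc23
F2 | step 7 | 1-methoxy-2-(4,5-dimethoxy-2-methylnaphthalen-1-yl)cyclohexa-1,3-diene | COC1=C(c2c(C)cc(OC)c3c(OC)cccc23)C=CCC1
F3 | step 7 | tert-butyl N-[(2R)-1-[3-acetyl-4-methoxy-5-(4,5-dimethoxy-2-methylnaphthalen-1-yl)bicyclo[2.2.2]octa-2,5-dien-2-yl]propan-2-yl]carbamate | COC12CCC(C=C1c3c(C)cc(OC)c4c(OC)cccc34)C(C[C@@H](C)NC(=O)OC(C)(C)C)=C2C(C)=O
F4 | step 2 | 8-methoxy-3-methylnaphthalen-1-ol | COc1cccc2cc(C)cc(O)c12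
F5 | step 2 | 4-bromo-8-methoxy-3-methylnaphthalen-1-ol | COc1cccc2c(Br)c(C)cc(O)c12
F6 | step 3 | methyl 2-(4,5-dimethoxy-2-methylnaphthalen-1-yl)-2-oxoacetate | COC(=O)C(=O)c1c(C)cc(OC)c2c(OC)cccc12
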